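## Retrosynthetic overview

1. Target ⇒ isofraxidin + a neopentyl C11 alcohol (aryl ether made second to last); the C3 ketone is unmasked last, which also settles C4.
2. C8 methyl (axial, cis to C11) ⇒ hydrogenolysis of a cyclopropane placed on the Δ7 alkene, which comes from the C8 ketone.
3. C9 quaternary centre and trans ring fusion ⇒ Li/NH3 reduction of a bicyclic enone with formaldehyde capture of the enolate.
4. Ring B is the only ring formed (ring A is bought as a carbocycle, the coumarin arrives intact) ⇒ aldol condensation of a triketone.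
5. Key C5–C6 bond ⇒ zinc homoenolate of pentan-3-one (from 1-ethylcyclopropanol) added to 2,3-dimethylcyclohex-2-ene-1,4-dione: two β-carbons, both normally electrophilic, are joined and the C5 quaternary centre is set.

Convention: C1–C11 are sesquiterpene locants (ring A = C1–C5, C10 with the ketone at C3; ring B = C5–C10; C11 = OCH2 on C9). The α face is that of H-10, C11 and the C8 methyl; the β face is that of the C4, C5 and C9 methyls. The target is (1R,2R,4aS,5R,8aR) in decalin numbering.

Assumption: 2,3-dimethylcyclohex-2-en-1-one and isofraxidin are bought; C4 stays epimerisable until the end, so intermediates are drawn with the final C4 configuration and any C4 epimer converges in step 12.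

## Route

Step 1
Reactants: 1 methyl propanoate
Product: 2 1-ethylcyclopropan-1-ol
Conditions: EtMgBr (2.4 equiv), Ti(OiPr)4 (10 mol %), Et2O, 20 °C; aq H2SO4
Reagents that add atoms: ethylmagnesium bromide, CC[Mg]Br
Why: Kulinkovich cyclopropanation, in which the titanacyclopropane made from EtMgBr and Ti(OiPr)4 adds twice to the ester carbonyl and supplies the two ring CH2 groups; no stereocentre is formed.

Step 2
Reactants: 3 2,3-dimethylcyclohex-2-en-1-one
Product: 4 2,3-dimethylcyclohex-2-ene-1,4-dione
Conditions: t-BuOOH (5 equiv), Pd(OH)2/C (5 mol %), K2CO3 (0.25 equiv), CH2Cl2, 4 °C; cold filtration through silica, used at once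
Reagents that add atoms: tert-butyl hydroperoxide, CC(C)(C)OO
Why: peroxy-radical allylic oxidation of an enone to the 1,4-enedione at the ring CH2 γ to the carbonyl, the most activated C–H; the product is handled cold and quickly because it can tautomerise to 2,3-dimethylhydroquinone.

Step 3
Reactants: 2 1-ethylcyclopropan-1-ol; 4 2,3-dimethylcyclohex-2-ene-1,4-dione
Product: 7 (2R,3R)-2,3-dimethyl-2-(3-oxopentyl)cyclohexane-1,4-dione, via zinc homoenolate 5 (not isolated), via silyl enol ether 6 (not isolated)
Conditions: 2 (2.4 equiv), Et2Zn (1.2 equiv), THF, 0 → 40 °C; then 4 (1.0 equiv), Cu(OTf)2 (5 mol %), phosphoramidite L1 (10 mol %; O,O′-(S)-1,1′-binaphthyl-2,2′-diyl N,N-bis[(R)-1-phenylethyl]phosphoramidite), Me3SiCl (2 equiv), toluene, −30 → 0 °C; 1 M HCl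
Reagents that add atoms: none
Why: Proposed new method: the zinc cyclopropoxide from 2 ring-opens to the chelated homoenolate 5, whose nucleophilic carbon is the normally electrophilic β-carbon of ethyl vinyl ketone, and after transmetalation to copper bearing L1 it adds, with Me3SiCl trapping of the enolate, to one enantiotopic face of the doubly activated tetrasubstituted alkene of 4, forming the C5–C6 bond and the C5 quaternary centre as R (the antipode of L1 is used if that is the one giving R; C4 is set later); the closest known reactions are the Cu-catalysed, Me3SiCl-promoted conjugate addition of zinc homoenolates to enones and the Cu/phosphoramidite asymmetric conjugate addition of dialkylzincs that builds quaternary centres.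

Step 4
Reactants: 7 (2R,3R)-2,3-dimethyl-2-(3-oxopentyl)cyclohexane-1,4-dione
Product: 8 (4aR,5R)-1,4a,5-trimethyl-4,4a,7,8-tetrahydronaphthalene-2,6(3H,5H)-dione
Conditions: pyrrolidine (0.3 equiv), AcOH (0.3 equiv), toluene, 60 °C
Reagents that add atoms: none
Why: enamine-mediated intramolecular aldol condensation (the second half of a Robinson annulation), in which the ethyl-ketone CH2 (C9) attacks the C10 ketone as the only six-ring closure and dehydration gives the conjugated enone; C5 is untouched and C4 equilibrates by enolisation.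

Step 5
Reactants: 8 (4aR,5R)-1,4a,5-trimethyl-4,4a,7,8-tetrahydronaphthalene-2,6(3H,5H)-dione
Product: 9 (1'R,8a'R)-1',5',8a'-trimethyl-3',4',8',8a'-tetrahydro-1'H-spiro[[1,3]dioxolane-2,2'-naphthalen]-6'(7'H)-one (C3 ethylene ketal of 8)
Conditions: HOCH2CH2OH, p-TsOH·H2O (0.2 equiv), 4 Å MS, 20 °C
Reagents that add atoms: ethane-1,2-diol, OCCO
Why: chemoselective ketalisation of the saturated C3 ketone, since the tetrasubstituted conjugated enone carbonyl is far less electrophilic (as in the mono-ketalisation of Wieland–Miescher-type diones).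

Step 6
Reactants: 9 C3 ethylene ketal of 8
Product: 11 (1'R,4a'R,5'R,8a'S)-5'-(hydroxymethyl)-1',5',8a'-trimethyl-3',4',4a',5',8',8a'-hexahydro-1'H-spiro[[1,3]dioxolane-2,2'-naphthalen]-6'(7'H)-one, via lithium enolate 10 (not isolated)
Conditions: Li (2.3 equiv), t-BuOH (1.0 equiv), NH3(l)/THF, −78 → −33 °C; isoprene; NH3 removed; THF, −78 °C, CH2O gas (from cracked paraformaldehyde); aq NH4Cl
Reagents that add atoms: formaldehyde, C=O
Why: dissolving-metal enone reduction with regiospecific enolate trapping (Stork reductive hydroxymethylation), where axial protonation at C10 gives the trans-decalin (10α-H anti to the 5β-methyl) and formaldehyde attacks the C9 enolate carbon from the α face, anti to the angular 5β-methyl, giving the 9α-CH2OH/9β-Me quaternary centre.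

Step 7
Reactants: 11 the β-hydroxy ketone from step 6
Product: 12 N'-[(1'R,4a'R,5'S,6'E,8a'S)-5'-(hydroxymethyl)-1',5',8a'-trimethyloctahydro-1'H-spiro[[1,3]dioxolane-2,2'-naphthalen]-6'-ylidene]-4-methylbenzenesulfonohydrazide
Conditions: TsNHNH2 (1.2 equiv), AcOH (cat.), THF, 50 °C
Reagents that add atoms: 4-methylbenzenesulfonohydrazide, Cc1ccc(cc1)S(=O)(=O)NN
Why: hydrazone condensation at the C8 ketone, with the N–NHTs group anti to quaternary C9 (E) and therefore syn to C7 as step 8 requires.

Step 8
Reactants: 12 the tosylhydrazone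
Product: 14 [(1'R,4a'R,5'R,8a'S)-1',5',8a'-trimethyl-3',4',4a',5',8',8a'-hexahydro-1'H-spiro[[1,3]dioxolane-2,2'-naphthalen]-5'-yl]methanol (Δ7 alkene), via vinyllithium 13 (not isolated)
Conditions: n-BuLi (3.5 equiv), TMEDA, THF, −78 → 20 °C; H2O
Reagents that add atoms: none
Why: Shapiro reaction, in which syn α-deprotonation can only occur at C7 (C9 has no hydrogen) and loss of sulfinate and N2 gives the C8 vinyllithium, protonated to the C7=C8 alkene; the C11 alkoxide is a spectator and no stereocentre is touched.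

Step 9
Reactants: 14 the Δ7 alkene
Product: 15 cyclopropane: 14 with a CH2 bridging C7 and C8 on the α face (syn to CH2OH and H-10)
Conditions: Et2Zn (3 equiv), CH2I2 (4 equiv), CH2Cl2, 0 → 20 °C
Reagents that add atoms: diiodomethane, ICI
Why: Simmons–Smith (Furukawa) cyclopropanation directed by the zinc alkoxide of the homoallylic C11–OH, which delivers CH2 to the α face (also the face free of the axial 9β- and 5β-methyls) and so fixes the new C8–C bond cis to C11.

Step 10
Reactants: 15 the cyclopropane
Product: 16 [(1'R,4a'R,5'R,6'R,8a'S)-1',5',6',8a'-tetramethyloctahydro-1'H-spiro[[1,3]dioxolane-2,2'-naphthalen]-5'-yl]methanol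
Conditions: H2 (4 atm), PtO2, AcOH/EtOAc, NaOAc, 20 °C
Reagents that add atoms: none
Why: catalytic cyclopropane hydrogenolysis at the less hindered external bond (C7–CH2, remote from quaternary C9), which turns the bridging carbon into the C8 methyl while the C8–C bond made in step 9 is not broken, so the axial 8α-methyl (trans to the 9β-methyl) is retained.

Step 11
Reactants: 16 the 8α-methyl alcohol; 17 isofraxidin (7-hydroxy-6,8-dimethoxy-2H-chromen-2-one)
Product: 19 7-{[(1'R,4a'R,5'R,6'R,8a'S)-1',5',6',8a'-tetramethyloctahydro-1'H-spiro[[1,3]dioxolane-2,2'-naphthalen]-5'-yl]methoxy}-6,8-dimethoxy-2H-chromen-2-one, via neopentyl triflate 18 (not isolated)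
Conditions: Tf2O (1.2 equiv), 2,6-lutidine (2 equiv), CH2Cl2, −40 → 0 °C; then 17 (1.5 equiv), Cs2CO3 (2 equiv), DMF, 20 → 50 °C
Reagents that add atoms: none
Why: Williamson-type SN2 displacement of a primary triflate by the cesium phenoxide, where the triflate leaving group offsets the neopentyl retardation and no β-hydrogen is available for elimination; no stereocentre is touched.

Step 12
Reactants: 19 the ketal ether
Product: 20 7-{[(1R,2R,4aS,5R,8aR)-1,2,4a,5-tetramethyl-6-oxodecahydronaphthalen-1-yl]methoxy}-6,8-dimethoxy-2H-chromen-2-one (CNP0225022.1)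
Conditions: 2 M HCl, THF, 40 °C
Reagents that add atoms: water, O
Why: acid hydrolysis of the dioxolane, after which acid-catalysed enolisation toward C4 lets the C4 methyl settle equatorial (4β, cis to the 5β-methyl, H-4 axial), the preferred epimer as in friedelin-type 3-ketones; the lactone, the aryl ether and the other four stereocentres are not affected, and any residual 4-epimer is separated and re-equilibrated.

## Compound list

1 | methyl propanoate | CCC(=O)OC | starting material
2 | 1-ethylcyclopropan-1-ol | CCC1(O)CC1 | intermediate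
3 | 2,3-dimethylcyclohex-2-en-1-one | CC1=C(C)C(=O)CCC1 | starting material
4 | 2,3-dimethylcyclohex-2-ene-1,4-dione | CC1=C(C)C(=O)CCC1=O | intermediate
5 | bis(3-oxopentyl)zinc (zinc homoenolate of pentan-3-one) | CCC(=O)CC[Zn]CCC(=O)CC | intermediate
6 | (2R)-2,3-dimethyl-2-(3-oxopentyl)-4-[(trimethylsilyl)oxy]cyclohex-3-en-1-one | CCC(=O)CC[C@@]1(C)C(=O)CCC(O[Si](C)(C)C)=C1C | intermediate
7 | (2R,3R)-2,3-dimethyl-2-(3-oxopentyl)cyclohexane-1,4-dione | O=C1CCC(=O)[C@H](C)[C@@]1(C)CCC(=O)CC | intermediate
8 | (4aR,5R)-1,4a,5-trimethyl-4,4a,7,8-tetrahydronaphthalene-2,6(3H,5H)-dione | CC1=C2CCC(=O)[C@H](C)[C@@]2(C)CCC1=O | intermediate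
9 | (1'R,8a'R)-1',5',8a'-trimethyl-3',4',8',8a'-tetrahydro-1'H-spiro[[1,3]dioxolane-2,2'-naphthalen]-6'(7'H)-one | CC1=C2CCC3(OCCO3)[C@H](C)[C@@]2(C)CCC1=O | intermediate
10 | lithium enolate (C8–OLi, C8=C9) of the trans-fused ketal ketone | [Li+].[O-]C1=C(C)[C@@H]2CCC3(OCCO3)[C@H](C)[C@@]2(C)CC1 | intermediate
11 | (1'R,4a'R,5'R,8a'S)-5'-(hydroxymethyl)-1',5',8a'-trimethyl-3',4',4a',5',8',8a'-hexahydro-1'H-spiro[[1,3]dioxolane-2,2'-naphthalen]-6'(7'H)-one | OC[C@@]1(C)[C@@H]2CCC3(OCCO3)[C@H](C)[C@@]2(C)CCC1=O | intermediate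
12 | (E)-tosylhydrazone of 11 at C8, (1'R,4a'R,5'S,8a'S) | OC[C@@]1(C)[C@@H]2CCC3(OCCO3)[C@H](C)[C@@]2(C)CC/C1=N\NS(=O)(=O)c1ccc(C)cc1 | intermediate
13 | C8 vinyllithium (Δ7) as its C11 lithium alkoxide | [Li+].[O-]C[C@@]1(C)[C@@H]2CCC3(OCCO3)[C@H](C)[C@@]2(C)CC=C1[Li] | intermediate
14 | [(1'R,4a'R,5'R,8a'S)-1',5',8a'-trimethyl-3',4',4a',5',8',8a'-hexahydro-1'H-spiro[[1,3]dioxolane-2,2'-naphthalen]-5'-yl]methanol | OC[C@@]1(C)[C@@H]2CCC3(OCCO3)[C@H](C)[C@@]2(C)CC=C1 | intermediate
15 | 7α,8α-methylene-bridged (cyclopropane) derivative of 14 | OC[C@@]1(C)[C@@H]2CCC3(OCCO3)[C@H](C)[C@@]2(C)C[C@H]4C[C@@H]14 | intermediate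
16 | [(1'R,4a'R,5'R,6'R,8a'S)-1',5',6',8a'-tetramethyloctahydro-1'H-spiro[[1,3]dioxolane-2,2'-naphthalen]-5'-yl]methanol | OC[C@@]1(C)[C@@H]2CCC3(OCCO3)[C@H](C)[C@@]2(C)CC[C@H]1C | intermediate
17 | isofraxidin (7-hydroxy-6,8-dimethoxy-2H-chromen-2-one) | COc1cc2ccc(=O)oc2c(OC)c1O | starting material
18 | trifluoromethanesulfonate of 16 | FC(F)(F)S(=O)(=O)OC[C@@]1(C)[C@@H]2CCC3(OCCO3)[C@H](C)[C@@]2(C)CC[C@H]1C | intermediate
19 | 7-{[(1'R,4a'R,5'R,6'R,8a'S)-1',5',6',8a'-tetramethyloctahydro-1'H-spiro[[1,3]dioxolane-2,2'-naphthalen]-5'-yl]methoxy}-6,8-dimethoxy-2H-chromen-2-one | COc1cc2ccc(=O)oc2c(OC)c1OC[C@@]1(C)[C@@H]2CCC3(OCCO3)[C@H](C)[C@@]2(C)CC[C@H]1C | intermediate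
20 | 7-{[(1R,2R,4aS,5R,8aR)-1,2,4a,5-tetramethyl-6-oxodecahydronaphthalen-1-yl]methoxy}-6,8-dimethoxy-2H-chromen-2-one | COc1cc2ccc(=O)oc2c(OC)c1OC[C@@]1(C)[C@@H]2CCC(=O)[C@H](C)[C@@]2(C)CC[C@H]1C | target

## Step count and risks

Total steps: 12. Longest linear sequence: 11 (3 → 20, steps 2–12).

Steps most likely to fail:

Step 3 (key homoenolate addition). The tetrasubstituted carbon may not react, the ee may be low, or 4 may tautomerise to the hydroquinone under the zinc alkoxide. Fallback, setting out from 4 (with 2): keep the homoenolate polarity but generate it as a radical under neutral conditions and resolve afterwards. With CeCl3 (5 mol %), n-Bu4NCl and 400 nm light in MeCN, alkoxy-radical ring opening of 2 gives the β-keto primary radical, which adds to 4 to give racemic 2,3-dimethyl-2-(3-oxopentyl)cyclohexane-1,4-dione F1. The conditions of step 4 convert it to racemic 1,4a,5-trimethyl-4,4a,7,8-tetrahydronaphthalene-2,6(3H,5H)-dione F2. Preparative chiral-phase SFC then gives the (4aR,5R) enantiomer, which is 8, where the route is rejoined before step 5.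

Step 10 (cyclopropane hydrogenolysis). Cleavage of the other external bond would put the methyl on C7. Fallback, setting out from 14: use a silicon tether so that the carbon can only end up on C8. Silylation with BrCH2SiMe2Cl/Et3N gives the (bromomethyl)dimethylsilyl ether of 14 F3. Bu3SnH/AIBN in benzene at 80 °C cyclises the silylmethyl radical 6-exo onto C8 from the α face to the cyclic siloxane (C11–O–SiMe2–CH2–C8) F4. Protodesilylation with n-Bu4NF in DMF at 80 °C cleaves the Si–C and Si–O bonds and gives 16 directly, rejoining the route before step 11.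

Step 11 (neopentyl etherification). SN2 at the neopentyl C11 with a 2,6-disubstituted phenoxide may be too slow, or rearrangement may compete. Fallback, setting out from 17 and 16: form the aryl–oxygen bond instead, so that no substitution at the neopentyl carbon is needed. Tf2O/pyridine converts 17 into 6,8-dimethoxy-2-oxo-2H-chromen-7-yl trifluoromethanesulfonate F5. Pd-catalysed C–O cross-coupling of F5 with alcohol 16 ([Pd(allyl)Cl]2, RockPhos, Cs2CO3, toluene, 90 °C) gives 19, rejoining the route before step 12.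

Further compounds

F1 | step 3 | racemic 2,3-dimethyl-2-(3-oxopentyl)cyclohexane-1,4-dione | O=C1CCC(=O)C(C)C1(C)CCC(=O)CC
F2 | step 3 | racemic 1,4a,5-trimethyl-4,4a,7,8-tetrahydronaphthalene-2,6(3H,5H)-dione | CC1=C2CCC(=O)C(C)C2(C)CCC1=O
F3 | step 10 | (bromomethyl)dimethylsilyl ether of 14 | BrC[Si](C)(C)OC[C@@]1(C)[C@@H]2CCC3(OCCO3)[C@H](C)[C@@]2(C)CC=C1
F4 | step 10 | cyclic siloxane (C11–O–SiMe2–CH2–C8, CH2 on the α face) | C[Si]1(C)OC[C@@]2(C)[C@@H]3CCC4(OCCO4)[C@H](C)[C@@]3(C)CC[C@H]2C1
F5 | step 11 | 6,8-dimethoxy-2-oxo-2H-chromen-7-yl trifluoromethanesulfonate | COc1cc2ccc(=O)oc2c(OC)c1OS(=O)(=O)C(F)(F)F
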